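**Retrosynthetic overview**
1. Target 15 is a trans-(3R,4R)-3,4-dibenzyl-γ-butyrolactone (ring atoms O1, C2(=O), C3, C4, C5). The phenol is unmasked last from benzyl ether 14, and the C3–benzyl bond is cut back to (R)-4-(3,4-dimethoxybenzyl)butyrolactone 8 plus benzylic bromide 12 (trans-selective enolate alkylation; 12 from syringaldehyde).
2. Lactone 8 is closed at the O1–C5 bond: O1 is inserted between C2 and C5 of achiral 3-(3,4-dimethoxybenzyl)cyclobutanone 6 by a catalytic enantioselective Baeyer–Villiger ring expansion.
3. Enabling feature: before the C3 substituent is added, C3 and C5 are both CH2 groups flanking C4. Removing O1 therefore collapses the lactone ring to a Cs-symmetric cyclobutanone with two enantiotopic α-methylenes, and the choice of which one migrates to oxygen builds the ring and fixes C4 (R) in one event.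
4. Cyclobutanone 6 comes from methyl eugenol by dichloroketene [2+2] cycloaddition and dechlorination. Ring order: cyclobutanone (step 1), then γ-lactone (step 3).

Key step: step 3

Assumption: the sense of induction of the chiral Sc(III)/N,N′-dioxide catalyst on this substrate is assigned in a first run by comparing the sign of rotation of lactone 8 with that of the known (R)-lactone; the ligand enantiomer that delivers (R)-8 is then used (both antipodes are accessible from L- or D-pipecolic acid).

**Route**

Step 1
Reactants: 1 4-allyl-1,2-dimethoxybenzene (methyl eugenol); 2 trichloroacetyl chloride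
Product: 4 rac-2,2-dichloro-3-(3,4-dimethoxybenzyl)cyclobutan-1-one, via dichloroketene 3 (not isolated)
Conditions: Zn–Cu couple, POCl3, Et2O, reflux (slow addition of 2)
Reagents that add atoms: none
Why: Thermal ketene–alkene [2+2] cycloaddition; the ketene carbonyl carbon should bond to the terminal alkene CH2, placing CCl2 next to the substituted carbon, and the racemic stereocentre formed loses its stereogenic character in step 2.

Step 2
Reactants: 4 rac-2,2-dichloro-3-(3,4-dimethoxybenzyl)cyclobutan-1-one
Product: 6 3-(3,4-dimethoxybenzyl)cyclobutan-1-one, via 2-chlorocyclobutanone 5 (not isolated)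
Conditions: Zn dust, AcOH, rt to 50 °C
Reagents that add atoms: none
Why: Stepwise reductive dehalogenation of an α,α-dichloro ketone through zinc enolates should give the Cs-symmetric cyclobutanone, in which the benzyl-bearing ring carbon is only prochiral.

Step 3
Reactants: 6 3-(3,4-dimethoxybenzyl)cyclobutan-1-one
Product: 8 (R)-4-(3,4-dimethoxybenzyl)dihydrofuran-2(3H)-one, via peroxy hemiketal 7 (not isolated)
Conditions: Sc(OTf)3 (5 mol %), chiral pipecolic-acid-derived N,N′-dioxide ligand (5 mol %, enantiomer chosen for the (R)-lactone), m-CPBA (1.2 equiv), EtOAc, −20 °C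
Reagents that add atoms: m-CPBA, OOC(=O)c1cccc(Cl)c1
Why: The Sc(III)-bound ketone should add m-CPBA to give peroxy hemiketal 7, and the chiral N,N′-dioxide pocket should let only one of the two enantiotopic α-CH2 groups lie antiperiplanar to the O–O bond, so that this CH2 (the future C5) migrates from the carbonyl carbon to the proximal peroxy oxygen as 3-chlorobenzoate leaves. The closest known reaction type is the chiral-Lewis-acid-catalysed Baeyer–Villiger desymmetrisation of 3-substituted cyclobutanones with peracids. The five-membered lactone is closed by ring expansion, a concerted 1,2-shift through a three-centre transition state that forms O1–C5 as C2–C5 breaks, and not by a Baldwin-type cyclisation. No stereocentre is created at the migrating carbon; the prochiral benzyl-bearing ring carbon becomes the C4 stereocentre, and its (R) configuration is fixed by catalyst control over which CH2 migrates. The step needs enantiotopic-group selectivity only: regioselectivity is not an issue because both α-carbons are CH2 groups of equal migratory aptitude, and chemoselectivity over arene oxidation is secured by the strain-accelerated reaction of the cyclobutanone at low temperature.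

Step 4
Reactants: 9 syringaldehyde (4-hydroxy-3,5-dimethoxybenzaldehyde)
Product: 10 4-(benzyloxy)-3,5-dimethoxybenzaldehyde
Conditions: BnBr, K2CO3, DMF, 60 °C
Reagents that add atoms: benzyl bromide, BrCc1ccccc1
Why: Williamson O-alkylation of the acidic para-formyl phenol should be straightforward despite the two flanking methoxy groups.

Step 5
Reactants: 10 4-(benzyloxy)-3,5-dimethoxybenzaldehyde
Product: 11 [4-(benzyloxy)-3,5-dimethoxyphenyl]methanol
Conditions: NaBH4, MeOH, 0 °C
Reagents that add atoms: none
Why: Borohydride reduction of an aryl aldehyde; the benzyl and methyl ethers are inert.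

Step 6
Reactants: 11 [4-(benzyloxy)-3,5-dimethoxyphenyl]methanol
Product: 12 2-(benzyloxy)-5-(bromomethyl)-1,3-dimethoxybenzene
Conditions: PBr3, CH2Cl2, 0 °C; used directly after a short filtration
Reagents that add atoms: phosphorus tribromide, BrP(Br)Br
Why: Bromination of a primary benzylic alcohol through its phosphite ester; the electron-rich bromide should be handled cold and not stored.

Step 7
Reactants: 8 (R)-4-(3,4-dimethoxybenzyl)dihydrofuran-2(3H)-one; 12 2-(benzyloxy)-5-(bromomethyl)-1,3-dimethoxybenzene
Product: 14 (3R,4R)-3-[4-(benzyloxy)-3,5-dimethoxybenzyl]-4-(3,4-dimethoxybenzyl)dihydrofuran-2(3H)-one, via lithium enolate 13 (not isolated)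
Conditions: LiHMDS (1.1 equiv), THF, −78 °C; then 12, −78 to −30 °C
Reagents that add atoms: none
Why: Kinetic alkylation of a β-substituted γ-butyrolactone enolate should occur on the face anti to the C4 benzyl group, giving the 3,4-trans (3R) isomer, which is also the thermodynamically preferred one; C4 is not acidic and is untouched.

Step 8
Reactants: 14 (3R,4R)-3-[4-(benzyloxy)-3,5-dimethoxybenzyl]-4-(3,4-dimethoxybenzyl)dihydrofuran-2(3H)-one
Product: 15 (3R,4R)-4-(3,4-dimethoxybenzyl)-3-(4-hydroxy-3,5-dimethoxybenzyl)dihydrofuran-2(3H)-one
Conditions: H2 (1 atm), 10 % Pd/C, EtOAc–EtOH, rt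
Reagents that add atoms: none
Why: Hydrogenolysis of the aryl benzyl ether under neutral conditions should leave the lactone, the methyl ethers and both stereocentres unchanged.

**Compound list**
1 | 4-allyl-1,2-dimethoxybenzene (methyl eugenol) | C=CCc1ccc(OC)c(OC)c1 | starting material
2 | trichloroacetyl chloride | ClC(Cl)(Cl)C(Cl)=O | starting material
3 | dichloroketene | ClC(Cl)=C=O | intermediate (not isolated)
4 | rac-2,2-dichloro-3-(3,4-dimethoxybenzyl)cyclobutan-1-one | COc1ccc(CC2CC(=O)C2(Cl)Cl)cc1OC | intermediate
5 | 2-chloro-3-(3,4-dimethoxybenzyl)cyclobutan-1-one (mixture of stereoisomers) | COc1ccc(CC2CC(=O)C2Cl)cc1OC | intermediate (not isolated)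
6 | 3-(3,4-dimethoxybenzyl)cyclobutan-1-one | COc1ccc(CC2CC(=O)C2)cc1OC | intermediate
7 | 3-(3,4-dimethoxybenzyl)-1-hydroxycyclobutyl 3-chlorobenzenecarboperoxoate (cis/trans mixture) | COc1ccc(CC2CC(O)(OOC(=O)c3cccc(Cl)c3)C2)cc1OC | intermediate (not isolated)
8 | (R)-4-(3,4-dimethoxybenzyl)dihydrofuran-2(3H)-one | COc1ccc(C[C@H]2COC(=O)C2)cc1OC | intermediate
9 | syringaldehyde (4-hydroxy-3,5-dimethoxybenzaldehyde) | COc1cc(C=O)cc(OC)c1O | starting material
10 | 4-(benzyloxy)-3,5-dimethoxybenzaldehyde | COc1cc(C=O)cc(OC)c1OCc1ccccc1 | intermediate
11 | [4-(benzyloxy)-3,5-dimethoxyphenyl]methanol | COc1cc(CO)cc(OC)c1OCc1ccccc1 | intermediate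
12 | 2-(benzyloxy)-5-(bromomethyl)-1,3-dimethoxybenzene | COc1cc(CBr)cc(OC)c1OCc1ccccc1 | intermediate
13 | lithium (R)-4-(3,4-dimethoxybenzyl)-4,5-dihydrofuran-2-olate | [Li+].COc1ccc(C[C@H]2COC([O-])=C2)cc1OC | intermediate (not isolated)
14 | (3R,4R)-3-[4-(benzyloxy)-3,5-dimethoxybenzyl]-4-(3,4-dimethoxybenzyl)dihydrofuran-2(3H)-one | COc1ccc(C[C@H]2COC(=O)[C@@H]2Cc2cc(OC)c(OCc3ccccc3)c(OC)c2)cc1OC | intermediate
15 | (3R,4R)-4-(3,4-dimethoxybenzyl)-3-(4-hydroxy-3,5-dimethoxybenzyl)dihydrofuran-2(3H)-one | COc1ccc(C[C@H]2COC(=O)[C@@H]2Cc2cc(OC)c(O)c(OC)c2)cc1OC | target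

**Step count:** 8 steps in total. Longest linear sequence: 5 steps (steps 1, 2, 3, 7, 8; the branch 4, 5, 6, 7, 8 is equally long).

**Steps most likely to fail**

Step 3 (key step). The catalyst may discriminate poorly between the two enantiotopic methylenes, because the prochiral centre carries a flexible benzyl arm and sits one atom away from the migrating carbon. Uncatalysed background oxidation by the peracid would erode the enantiomeric purity further. Fallback: set out from 6 and desymmetrise by enantioselective deprotonation instead of oxygen insertion. A chiral lithium amide (lithium bis(1-phenylethyl)amide, the antipode that removes the required proton) with in situ Et3SiCl in THF at −100 °C should give the (R)-triethylsilyl enol ether F1. Ozonolysis in CH2Cl2–MeOH at −78 °C, stopped at the first sign of excess ozone, with NaBH4 work-up should give the hydroxy acid F2, which should lactonise on acidification and rejoin the route at 8.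

Step 7. Facial selectivity of the enolate attack may be incomplete, proton exchange between product and enolate may lead to double alkylation, and the electron-rich bromide may ionise and self-condense before it is consumed. Fallback: set out from 8 and use aldehyde 10 in place of bromide 12, so that steps 5 and 6 are not needed. Aldol addition of lithium enolate 13 to 10 in THF at −78 °C should give the aldol adduct F3, trans at the ring and a mixture at the carbinol carbon. Hydrogenolysis (H2, Pd/C, AcOH, catalytic HClO4) should then remove the benzylic hydroxyl and the O-benzyl group in one operation, so that both carbinol epimers converge on 15.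

Step 1. Dichloroketene may oligomerise faster than it adds to the unactivated monosubstituted alkene, and zinc chloride may move the allyl double bond into conjugation with the arene. Fallback: set out from 1 and use a keteniminium [2+2] cycloaddition instead. N,N-Dimethylacetamide, Tf2O and 2,4,6-collidine in refluxing 1,2-dichloroethane should generate N,N-dimethylketeniminium triflate F4, which should add to 1 to give the cyclobutaniminium triflate F5. Aqueous NaHCO3 hydrolysis should then give 6 directly, so the fallback rejoins the route at 6 and also bypasses step 2.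

Further compounds
F1 | step 3 | (R)-{[3-(3,4-dimethoxybenzyl)cyclobut-1-en-1-yl]oxy}triethylsilane | COc1ccc(C[C@H]2C=C(O[Si](CC)(CC)CC)C2)cc1OC
F2 | step 3 | (R)-4-(3,4-dimethoxyphenyl)-3-(hydroxymethyl)butanoic acid | COc1ccc(C[C@H](CC(=O)O)CO)cc1OC
F3 | step 7 | (3S,4R)-3-{[4-(benzyloxy)-3,5-dimethoxyphenyl](hydroxy)methyl}-4-(3,4-dimethoxybenzyl)dihydrofuran-2(3H)-one (both carbinol epimers) | COc1ccc(C[C@H]2COC(=O)[C@@H]2C(O)c2cc(OC)c(OCc3ccccc3)c(OC)c2)cc1OC
F4 | step 1 | N,N-dimethylketeniminium triflate | C=C=[N+](C)C.[O-]S(=O)(=O)C(F)(F)F
F5 | step 1 | N-[3-(3,4-dimethoxybenzyl)cyclobutylidene]-N-methylmethanaminium triflate | COc1ccc(CC2CC(=[N+](C)C)C2)cc1OC.[O-]S(=O)(=O)C(F)(F)F
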